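**Remarks on the chemistry (conventions, one correction, two assumptions)**

- Drimane numbering is used throughout: decalin C1–C10, C11 on C9, ring C C1′–C5′. Unless stated otherwise every decalin is trans-fused with 5α-H, 9α-H (C11 β, equatorial) and 10β-CH3.
- Correction: a C5 dienoate (methyl penta-2,4-dienoate) cannot supply C5–C8. A C4-centred radical adds to its terminal carbon and leaves four further carbons, so a methylene would be inserted between C4 and the diene. The result would be a dodecatrienoyl homologue whose cycloaddition would close a seven-membered ring A. Only four carbons (C5–C8) may follow C4. The route therefore builds C4–C8 from 2,2-dimethylpent-4-enal by two Wittig homologations.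
- Precursor design: the dienol ether is carried as the triisopropylsilyl ether rather than the tert-butyldimethylsilyl ether, because it is more robust towards the cationic copper Lewis acid and does not migrate between O8 and O11 later. The E geometry of C9=C10 is fixed by a stereoretentive cross-coupling, not by olefination of a methyl ketone. The skeletons of precursor and cycloadduct are unchanged.
- Assumption 1: the (R,R) antipode of 2,2′-isopropylidenebis(4-tert-butyl-2-oxazoline) (tBu-box) is chosen from the square-planar chelate model, in which the diene adds to the enoyl face remote from the nearer tert-butyl group. If the sense proved opposite, the (S,S) ligand would be used with no other change.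
- Assumption 2: in the oxazaborolidine reduction of step 21 the two flanks of the C5′ ketone are taken to differ enough for facial selection. The catalyst is used as the enantiomer that delivers the drawn 5′S configuration of 31.

## Structural features

The target is a trans-decalin (rings A and B, drimane skeleton) joined from C9 through an exocyclic C11=C1′ double bond to a five-membered ring C. Ring C is a 4-ylidene-3-hydroxycyclopent-2-enone (vinylogous acid, C2′–OH/C4′=O) with chlorine on C5′. Ring B carries four contiguous stereocentres: C5 (α-H), quaternary C10 (β-CH3), C9 (β-C11) and quaternary C8 (axial β-OH, equatorial α-CH3, syn-axial to the C10 methyl). C9 is flanked by two fully substituted carbons, and C4 is gem-dimethylated. The fifth stereocentre, C5′ (R), sits in ring C on the side of the C11=C1′ bond remote from C9, so the decalin cannot control it. The fragile points are: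

- the allylic α-chloro ketone C5′, which can enolise or shift to the endocyclic chloro-enedione tautomer, losing both C5′ and the alkene geometry;
- the tertiary C8 alcohol, open to dehydration and, once C11 is a carbonyl, to retro-aldol cleavage or β-elimination;
- the electrophilic C11.

The real difficulty is twofold: the congested decalin in one absolute configuration, and ring C with the decalin cis to C2′ and C5′ in the R configuration. The key step exploits ring B: oxygen on C8, an acyl-level carbon on C9 and a methyl-bearing quaternary C10 are the retron of a 1-oxydiene (C5=C6–C7=C8) adding to a β-methyl enoyl dienophile (C9=C10). The four-carbon tether C1–C4 closes ring A in the same event.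

## Logic of the disconnections

**C5′–Cl and the masking groups (33 ⇒ 32 ⇒ 31 ⇒ 30).** 33 is first re-masked as 32 (isopropyl enol ether at O4′, silyl ether at O8). The C5′–Cl bond of 32 is then cut to the C5′–O bond of 31, and that to the C5′ carbonyl of 30. The cut is made here because only a reagent can set C5′, and a ketone offers an enantioface. The gain is that 30 has no stereocentre in ring C. The forward steps must deliver hydride to C5′ only (not to the vinylogous-ester carbonyl C2′, not to C11), must substitute with clean inversion, and must unmask without enolising C5′.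

**C1′–C2′ (30 ⇒ 29).** Cutting this bond in the sense of a 1,2-acyl shift turns the cyclopentenedione into the cyclobutenone 29 with a C11≡C1′ alkyne. The shift is anti to the metal, so the decalin ends cis to C2′ as in 33, and the whole oxygenation pattern of ring C is already present. Ring C becomes a four-membered ring plus an alkyne. The forward step must move the acyl carbon, not the vinyl carbon, and must not isomerise the new alkene.

**C1′–carbinol carbon (29 ⇒ 24 + 27; 27 ⇒ 25).** The acetylide of 24 adds to one carbonyl of 27, and 27 comes from 25 by mono-reduction. This cut joins the two halves convergently and late. The addition must go to the carbonyl next to the alkoxy-bearing carbon, because that decides which acyl carbon migrates afterwards.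

**C11≡C1′ and the C11/C8 functional groups (24 ⇒ 23 ⇒ 22 ⇒ 21 ⇒ 20).** The alkyne is cut to the C11 aldehyde of 23 (one-carbon homologation), which goes back through 22 and 21 to 20. O8 must be silylated before C11 becomes a carbonyl, because H9 and O8 are trans-diaxial and the free β-hydroxy aldehyde could undergo retro-aldol cleavage.

**C8–CH3 and redox adjustment (20 ⇒ 19 ⇒ 18 ⇒ 17 ⇒ 16 ⇒ 15 ⇒ 14).** The C8–CH3 bond is cut to the ketone 19. The axial C10 methyl then forces the nucleophile to the α face, which gives the axial 8β-hydroxyl. 19 goes back by oxidation, desilylation, O11 protection, imide reduction and saturation of C6=C7 to 14. The gain is that 14 needs only a C8–O bond with hydrogen on C8. The organometallic must add without enolising C9 or eliminating O11.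

**C5–C10 and C8–C9 (14 ⇒ 13).** Both bonds are cut together in a retro-[4+2] step that opens rings A and B and removes all four stereocentres. The forward step needs one transition-state topology (carbonyl endo) and one enantioface.

**C1–C10 (13 ⇒ 11 + 6, through 12).** This sp3–sp2 bond is cut because a vinyl iodide of fixed geometry transfers its geometry to C9=C10, and a terminal alkene is a latent C1 nucleophile. Hydroboration must touch only the terminal alkene, and the coupling must spare the imide and the dienol ether.

**C7=C8–O, C6=C7 and C5–C6 (11 ⇒ 10 ⇒ 9 ⇒ 7).** The dienol ether is cut to the enal 10, then C6=C7 (two-carbon olefination) to 9, then C5–C6 (one-carbon homologation) to 7, which already holds quaternary C4. The γ-deprotonation must give the E,E diene.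

**N–acyl and C–I (6 ⇒ 3 + 4; 3 ⇒ 1).** Acylation of 4 and hydroiodination of 1 lead back to commercial materials.

## Other disconnections considered

**Alternative 1:** The cut is the C4′–C5′ bond of ring C, reached by contracting a six-membered ring. The precursor is the chlorohydroxyquinone A2 (3-chloro-5-hydroxy-2-(8β-hydroxydriman-11-yl)-1,4-benzoquinone). In the forward step A2 would react in alkaline H2O2 with CuSO4 through its 1,2-dione tautomer. Hydroxide adds to the carbonyl next to the chlorinated carbon, that carbon shifts to the neighbouring carbonyl carbon (benzilic-acid-type shift), and the extruded carbon is lost as CO2 to give the chlorocyclopentenedione A1.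

- In favour: it follows the likely biogenesis; carbon, oxygen and chlorine of ring C come from a simple arene; the two halves are joined convergently at C11.
- Against: A1 is the endocyclic tautomer of the target. The hydrogen shift from C11 to C5′ that is still needed creates both the C11=C1′ geometry and C5′ with nothing to direct them. A chloroquinone is also open to displacement of chloride and to epoxidation under the same alkaline peroxide, and the site of hydroxide addition decides which carbon is lost.
- Structure: the chosen plan fixes the alkene geometry by the anti acyl shift and C5′ by reagent control. If the target is the thermodynamic member of its tautomer family, the alternative is its equal on this point.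
- Mechanism: the contraction has several competing channels, whereas each ring-C step of the chosen route is one defined event.
- Step economy: the alternative is better for ring C (about two operations from A2 against seven, steps 17–23). It is only equal for the decalin, which must still be made with the 8β-hydroxyl.

**Alternative 2:** The cut is C9–C10. The precursor is the β-keto ester A4 (methyl 3-oxo-5-[(1S)-2,6,6-trimethyl-4-oxocyclohex-2-en-1-yl]pentanoate), which would come from (S)-α-ionone A5 by allylic oxidation and side-chain adjustment. In the forward step the C9 carbanion adds to C10, the β-carbon of the ring enone, in a 6-exo Michael closure of ring B to give the decalin-2,8-dione ester A3.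

- In favour: cheap terpenoid carbon, robust anionic chemistry, and C8 already a ketone and C11 already an ester. On the C8 oxidation level the alternative is better than the chosen plan, which needs steps 11 and 12 to reach the ketone.
- Against: stereoelectronically preferred axial attack on the enone favours the cis ring fusion, so the trans fusion would rest on equilibration through retro-Michael reaction. The C2 carbonyl must later be removed in the presence of the C8 ketone, which costs several steps. The β-keto ester must still be reduced and protected before the methyl can be added. A5 is the less accessible antipode of α-ionone.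
- Structure: the alternative forms one ring and two stereocentres under substrate control; the chosen step forms two rings and four stereocentres under catalyst control.
- Mechanism: the alternative is reversible and under thermodynamic control; the chosen step is kinetic and suprafacial.
- Step economy: roughly equal once the C2 deoxygenation is counted.

**Alternative 3:** The cut is C8–C9 together with O8–C11. The precursor is the keto acid A7 (8-oxo-8,9-secodriman-11-oic acid). In the forward step the activated acid forms an ammonium enolate at C9 under a nucleophilic amine catalyst. The enolate adds to the C8 methyl ketone, and the C8 alkoxide closes the β-lactone A6.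

- In favour: the C8 carbinol with its methyl and the C9 centre are made in one operation, and the four-membered lactone enforces the cis O8/C11 relationship. The chair-like closure that keeps C11 equatorial and puts oxygen, not the C8 methyl, syn-axial to the C10 methyl leads to the required isomer. On this point the alternative is better than the chosen plan, which spends steps 11–13 on the same result. The β-lactone is also a ready acyl donor for C11.
- Against: A7 already needs the trans C5/C10 pair with quaternary C10 on a cyclohexane. That is a separate asymmetric problem, which the cycloaddition of the chosen plan solves together with ring formation. Aldol-lactonisation onto a hindered methyl ketone next to a quaternary carbon is demanding.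
- Structure: the alternative sets two of the four ring-B centres; the chosen step sets all four.
- Mechanism: stepwise aldol and acyl transfer against a cycloaddition.
- Step economy: probably equal overall, because the steps saved after the key step are spent on A7.

Key step: step 7

## Route

Step 1
Reactants: 1 but-2-ynoic acid
Product: 3 (E)-3-iodobut-2-enoic acid, via (Z)-3-iodobut-2-enoic acid 2 (not isolated)
Conditions: 57% aq HI, 25 °C; then neat, 130 °C (sealed tube); recrystallise
Reagents that add atoms: hydrogen iodide, I
Why: Conjugate anti hydroiodination of the ynoic acid gives the Z acid, and heating should equilibrate it to the E acid (iodine trans to carboxyl), which is purified by crystallisation. This geometry later becomes that of C9=C10.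

Step 2
Reactants: 3 (E)-3-iodobut-2-enoic acid; 4 oxazolidin-2-one
Product: 6 3-[(E)-3-iodobut-2-enoyl]oxazolidin-2-one, via (E)-3-iodobut-2-enoic pivalic anhydride 5 (not isolated)
Conditions: PivCl, Et3N, THF, −20 °C; then 4, LiCl, 25 °C
Reagents that add atoms: none
Why: N-acylation of the oxazolidinone through the mixed anhydride, assisted by LiCl; no stereocentre is formed and the vinyl iodide is not touched.

Step 3
Reactants: 7 2,2-dimethylpent-4-enal
Product: 9 3,3-dimethylhex-5-enal, via 6-methoxy-4,4-dimethylhexa-1,5-diene 8 (not isolated)
Conditions: Ph3P(CH2OMe)Cl, KOtBu, THF, 0 °C; then 2 M aq HCl, THF, 25 °C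
Reagents that add atoms: (methoxymethyl)triphenylphosphonium chloride, COC[P+](c1ccccc1)(c1ccccc1)c1ccccc1.[Cl-]; water, O
Why: Wittig methoxymethylenation of the non-enolisable aldehyde and hydrolysis of the enol ether give the one-carbon homologue, placing the C5 methylene between quaternary C4 and the carbonyl.

Step 4
Reactants: 9 3,3-dimethylhex-5-enal
Product: 10 (E)-5,5-dimethylocta-2,7-dienal
Conditions: Ph3P=CHCHO, toluene, 80 °C
Reagents that add atoms: (triphenylphosphoranylidene)acetaldehyde, O=CC=P(c1ccccc1)(c1ccccc1)c1ccccc1
Why: Wittig olefination with the stabilised formyl ylide should give the E enal (C6=C7, C8 aldehyde) under thermodynamic control.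

Step 5
Reactants: 10 (E)-5,5-dimethylocta-2,7-dienal
Product: 11 triisopropyl{[(1E,3E)-5,5-dimethylocta-1,3,7-trien-1-yl]oxy}silane
Conditions: TIPSOTf, Et3N, Et2O, −78 → 0 °C
Reagents that add atoms: triisopropylsilyl trifluoromethanesulfonate, CC(C)[Si](C(C)C)(C(C)C)OS(=O)(=O)C(F)(F)F
Why: Soft enolisation (O-silylation, then γ-deprotonation at C5) gives the silyl dienol ether. The s-trans enal gives the E enol ether, and the tert-alkyl group on C5 forces E at the new C5=C6 bond.

Step 6
Reactants: 11 triisopropyl{[(1E,3E)-5,5-dimethylocta-1,3,7-trien-1-yl]oxy}silane; 6 3-[(E)-3-iodobut-2-enoyl]oxazolidin-2-one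
Product: 13 3-[(2E,8E,10E)-3,7,7-trimethyl-11-(triisopropylsilyloxy)undeca-2,8,10-trienoyl]oxazolidin-2-one, via B-alkyl-9-borabicyclononane 12 (not isolated)
Conditions: 9-BBN-H, THF, 0 → 25 °C; then 6, Pd(dppf)Cl2 (5 mol%), AsPh3, Cs2CO3, DMF/H2O, 25 °C
Reagents that add atoms: none
Why: 9-BBN should hydroborate only the monosubstituted terminal alkene, anti-Markovnikov. The B-alkyl Suzuki–Miyaura coupling forms C1–C10 with retention at the vinyl iodide, so C9=C10 is E, and the silyl dienol ether tolerates the mild base.

Step 7
Reactants: 13 3-[(2E,8E,10E)-3,7,7-trimethyl-11-(triisopropylsilyloxy)undeca-2,8,10-trienoyl]oxazolidin-2-one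
Product: 14 3-[8β-(triisopropylsilyloxy)-12-nordrim-6-en-11-oyl]oxazolidin-2-one
Conditions: [Cu((R,R)-tBu-box)](SbF6)2 (10 mol%), 4 Å MS, CH2Cl2, 25 °C
Reagents that add atoms: none
Why: The imide binds the divalent copper complex through both carbonyl oxygens in a distorted square-planar chelate, which holds the enoyl unit s-cis and lowers its LUMO; the 1-silyloxydiene, with its largest HOMO coefficient at C5, attacks the β-carbon C10 and the ring closes at C8–C9, possibly asynchronously (a Mukaiyama–Michael-like first bond, then closure). The closest known reaction type is the bis(oxazoline)–copper-catalysed enantioselective intramolecular Diels–Alder reaction of trienimides. Ring B is closed by the [4+2] event itself, and ring A by the four-atom tether C1–C4 in the 1,7,9-decatriene mode through a chair-like tether helped by the gem-dimethyl group at C4. C9 and C10 follow from the E dienophile (C11 and the C10 methyl cis), C5 and C8 from the E,E diene (the inside hydrogens H5 and H8 cis), and the trans fusion from the carbonyl-endo transition state, which puts C11, the C10 methyl and the silyloxy group on the β face and H5, H8 and H9 on the α face. The absolute sense comes from the ligand: the tert-butyl group next to the enoyl arm covers the Re face of C9, so C8 of the diene should add to the Si face with the (R,R) ligand. The step needs carbonyl-endo selectivity, secured by the bidentate Lewis acid on the imide, and one enantioface, secured by the C2-symmetric ligand; the bulky silyl group and the sieves protect the dienol ether from desilylation.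

Step 8
Reactants: 14 3-[8β-(triisopropylsilyloxy)-12-nordrim-6-en-11-oyl]oxazolidin-2-one
Product: 15 3-[8β-(triisopropylsilyloxy)-12-nordriman-11-oyl]oxazolidin-2-one
Conditions: H2 (1 atm), 10% Pd/C, EtOAc, 25 °C
Reagents that add atoms: none
Why: Heterogeneous hydrogenation of the disubstituted C6=C7 bond; no stereocentre is formed, and the imide and silyl ether are inert.

Step 9
Reactants: 15 3-[8β-(triisopropylsilyloxy)-12-nordriman-11-oyl]oxazolidin-2-one
Product: 16 8β-(triisopropylsilyloxy)-12-nordriman-11-ol
Conditions: LiBH4, H2O (1 equiv), Et2O, 0 °C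
Reagents that add atoms: none
Why: Borohydride reduction of the lithium-chelated exocyclic imide carbonyl gives the primary alcohol and releases the oxazolidinone; C9 is not epimerised.

Step 10
Reactants: 16 8β-(triisopropylsilyloxy)-12-nordriman-11-ol
Product: 17 11-benzyloxy-8β-(triisopropylsilyloxy)-12-nordrimane
Conditions: NaH, BnBr, Bu4NI (cat.), DMF, 0 → 25 °C
Reagents that add atoms: benzyl bromide, BrCc1ccccc1
Why: Williamson etherification of the primary alkoxide; the triisopropylsilyl group should not migrate from O8 to O11 under these conditions.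

Step 11
Reactants: 17 11-benzyloxy-8β-(triisopropylsilyloxy)-12-nordrimane
Product: 18 11-benzyloxy-12-nordriman-8β-ol
Conditions: Bu4NF, THF, 60 °C
Reagents that add atoms: none
Why: Fluoride-induced desilylation of the hindered axial silyl ether; the benzyl ether is untouched.

Step 12
Reactants: 18 11-benzyloxy-12-nordriman-8β-ol
Product: 19 11-benzyloxy-12-nordriman-8-one
Conditions: Dess–Martin periodinane, CH2Cl2, 25 °C
Reagents that add atoms: none
Why: Dess–Martin oxidation under near-neutral conditions, so the β-benzyloxy ketone should not eliminate and C9 keeps its equatorial substituent.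

Step 13
Reactants: 19 11-benzyloxy-12-nordriman-8-one
Product: 20 11-benzyloxydriman-8β-ol
Conditions: MeMgBr, CeCl3, THF, −78 °C
Reagents that add atoms: methylmagnesium bromide, C[Mg]Br
Why: Organocerium 1,2-addition, which is weakly basic and so avoids enolisation at C9 and loss of O11. The axial C10 methyl blocks the β face, so the methyl group enters equatorially from the α face and gives the axial 8β-hydroxyl.

Step 14
Reactants: 20 11-benzyloxydriman-8β-ol
Product: 21 11-benzyloxy-8β-(triethylsilyloxy)drimane
Conditions: TESOTf, 2,6-lutidine, CH2Cl2, 0 → 25 °C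
Reagents that add atoms: triethylsilyl trifluoromethanesulfonate, CC[Si](CC)(CC)OS(=O)(=O)C(F)(F)F
Why: Silyl triflate silylation of the hindered tertiary alcohol; the ether prevents retro-aldol cleavage and alkoxide interference once C11 is a carbonyl.

Step 15
Reactants: 21 11-benzyloxy-8β-(triethylsilyloxy)drimane
Product: 22 8β-(triethylsilyloxy)driman-11-ol
Conditions: H2 (1 atm), 10% Pd/C, EtOAc, 25 °C
Reagents that add atoms: none
Why: Hydrogenolysis of the benzyl ether in a neutral, non-protic solvent, which the tertiary triethylsilyl ether should survive.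

Step 16
Reactants: 22 8β-(triethylsilyloxy)driman-11-ol
Product: 23 8β-(triethylsilyloxy)driman-11-al
Conditions: Dess–Martin periodinane, CH2Cl2, 25 °C
Reagents that add atoms: none
Why: Dess–Martin oxidation of the primary alcohol without base, so that the trans-diaxial H9/O8 pair is not exposed to elimination; the equatorial aldehyde is the stable C9 epimer.

Step 17
Reactants: 23 8β-(triethylsilyloxy)driman-11-al
Product: 24 11-methylidyne-8β-(triethylsilyloxy)drimane
Conditions: MeC(O)C(N2)P(O)(OMe)2, K2CO3, MeOH, 0 → 25 °C
Reagents that add atoms: dimethyl (1-diazo-2-oxopropyl)phosphonate, COP(=O)(OC)C(=[N+]=[N-])C(C)=O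
Why: Ohira–Bestmann (Seyferth–Gilbert) homologation; the alkylidene carbene rearranges by 1,2-hydrogen shift to the terminal alkyne C11≡C1′, the new carbon being C1′.

Step 18
Reactants: 25 3,4-di(propan-2-yloxy)cyclobut-3-ene-1,2-dione
Product: 27 3-(propan-2-yloxy)cyclobut-3-ene-1,2-dione, via 4-hydroxy-2,3-di(propan-2-yloxy)cyclobut-2-en-1-one 26 (not isolated)
Conditions: LiAlH(OtBu)3, THF, −78 → −20 °C; then 6 M aq HCl, CH2Cl2, 25 °C
Reagents that add atoms: water, O
Why: Mono-reduction of one squarate carbonyl, then acid-induced 1,3-transposition (loss of the hydroxyl, attack of water on the alkoxy-stabilised cation, loss of propan-2-ol), gives the semisquarate ester. This is a known type of preparation.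

Step 19
Reactants: 24 11-methylidyne-8β-(triethylsilyloxy)drimane; 27 3-(propan-2-yloxy)cyclobut-3-ene-1,2-dione
Product: 29 4-hydroxy-3-(propan-2-yloxy)-4-{[8β-(triethylsilyloxy)driman-11-ylidyne]methyl}cyclobut-2-en-1-one, via lithium acetylide 28 (not isolated)
Conditions: n-BuLi, THF, −78 °C; then 27, −78 °C
Reagents that add atoms: none
Why: The acetylide should add 1,2 to the more electrophilic carbonyl (next to the alkoxy-bearing carbon, not the vinylogous-ester carbonyl). This fixes which acyl carbon migrates next; the new carbinol centre is lost in step 20, so both epimers are used.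

Step 20
Reactants: 29 4-hydroxy-3-(propan-2-yloxy)-4-{[8β-(triethylsilyloxy)driman-11-ylidyne]methyl}cyclobut-2-en-1-one
Product: 30 (2E)-4-(propan-2-yloxy)-2-[8β-(triethylsilyloxy)driman-11-ylidene]cyclopent-4-ene-1,3-dione
Conditions: Pd(OCOCF3)2 (5 mol%), THF, 25 °C
Reagents that add atoms: none
Why: Palladium-catalysed ring expansion of a 4-alkynyl-4-hydroxycyclobutenone: the divalent palladium activates the alkyne, the ring acyl carbon (C2′) shifts to C1′ anti to the metal, and protonolysis of the vinyl–palladium bond regenerates the catalyst. The anti shift places the decalin cis to C2′, which is the geometry of the target.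

Step 21
Reactants: 30 (2E)-4-(propan-2-yloxy)-2-[8β-(triethylsilyloxy)driman-11-ylidene]cyclopent-4-ene-1,3-dione
Product: 31 (4S,5Z)-4-hydroxy-3-(propan-2-yloxy)-5-[8β-(triethylsilyloxy)driman-11-ylidene]cyclopent-2-en-1-one
Conditions: 2-methyl-CBS-oxazaborolidine (20 mol%, antipode chosen for the 5′S configuration), catecholborane, toluene, −78 °C
Reagents that add atoms: none
Why: Corey–Bakshi–Shibata reduction; hydride should go 1,2 to the more electrophilic C5′ ketone and not to the vinylogous-ester carbonyl C2′. The face is set by the catalyst, because the decalin is too remote, and the appropriate catalyst enantiomer is expected to give the 5′S alcohol.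

Step 22
Reactants: 31 (4S,5Z)-4-hydroxy-3-(propan-2-yloxy)-5-[8β-(triethylsilyloxy)driman-11-ylidene]cyclopent-2-en-1-one
Product: 32 (4R,5E)-4-chloro-3-(propan-2-yloxy)-5-[8β-(triethylsilyloxy)driman-11-ylidene]cyclopent-2-en-1-one
Conditions: PPh3, Cl3CC(O)CCl3, CH2Cl2, −20 → 0 °C
Reagents that add atoms: hexachloroacetone, ClC(Cl)(Cl)C(=O)C(Cl)(Cl)Cl
Why: Appel-type chlorination; the oxyphosphonium salt is displaced by chloride in an SN2 step with inversion (5′S alcohol to 5′R chloride). This reagent pair is known to convert allylic alcohols without allylic transposition, and the electron-poor ring disfavours ionisation.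

Step 23
Reactants: 32 (4R,5E)-4-chloro-3-(propan-2-yloxy)-5-[8β-(triethylsilyloxy)driman-11-ylidene]cyclopent-2-en-1-one
Product: 33 (4E,5R)-5-chloro-3-hydroxy-4-(8β-hydroxydriman-11-ylidene)cyclopent-2-en-1-one
Conditions: 2 M aq HCl, THF, 25 °C
Reagents that add atoms: water, O
Why: Acid hydrolysis of the vinylogous ester (addition–elimination at C4′) together with cleavage of the silyl ether; the 1,3-dione should enolise to the conjugated vinylogous acid of the target.

## Compound list

1 | but-2-ynoic acid | CC#CC(=O)O | starting material
2 | (Z)-3-iodobut-2-enoic acid | C/C(I)=C/C(=O)O | intermediate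
3 | (E)-3-iodobut-2-enoic acid | C/C(I)=C\C(=O)O | intermediate
4 | oxazolidin-2-one | O=C1NCCO1 | starting material
5 | (E)-3-iodobut-2-enoic pivalic anhydride | C/C(I)=C\C(=O)OC(=O)C(C)(C)C | intermediate
6 | 3-[(E)-3-iodobut-2-enoyl]oxazolidin-2-one | C/C(I)=C\C(=O)N1CCOC1=O | intermediate
7 | 2,2-dimethylpent-4-enal | C=CCC(C)(C)C=O | starting material
8 | 6-methoxy-4,4-dimethylhexa-1,5-diene (E/Z mixture at the enol ether) | C=CCC(C)(C)C=COC | intermediate
9 | 3,3-dimethylhex-5-enal | C=CCC(C)(C)CC=O | intermediate
10 | (E)-5,5-dimethylocta-2,7-dienal | C=CCC(C)(C)C/C=C/C=O | intermediate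
11 | triisopropyl{[(1E,3E)-5,5-dimethylocta-1,3,7-trien-1-yl]oxy}silane | C=CCC(C)(C)/C=C/C=C/O[Si](C(C)C)(C(C)C)C(C)C | intermediate
12 | 9-[(5E,7E)-4,4-dimethyl-8-(triisopropylsilyloxy)octa-5,7-dien-1-yl]-9-borabicyclo[3.3.1]nonane | CC(C)[Si](O/C=C/C=C/C(C)(C)CCCB1C2CCCC1CCC2)(C(C)C)C(C)C | intermediate
13 | 3-[(2E,8E,10E)-3,7,7-trimethyl-11-(triisopropylsilyloxy)undeca-2,8,10-trienoyl]oxazolidin-2-one | O=C(N1CCOC1=O)/C=C(\C)CCCC(C)(C)/C=C/C=C/O[Si](C(C)C)(C(C)C)C(C)C | intermediate
14 | 3-[8β-(triisopropylsilyloxy)-12-nordrim-6-en-11-oyl]oxazolidin-2-one (trans-fused; 5α-H, 8α-H, 9α-H, 10β-CH3) | CC1(C)CCC[C@]2(C)[C@@H](C(=O)N3CCOC3=O)[C@@H](O[Si](C(C)C)(C(C)C)C(C)C)C=C[C@@H]12 | intermediate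
15 | 3-[8β-(triisopropylsilyloxy)-12-nordriman-11-oyl]oxazolidin-2-one | CC1(C)CCC[C@]2(C)[C@@H](C(=O)N3CCOC3=O)[C@@H](O[Si](C(C)C)(C(C)C)C(C)C)CC[C@@H]12 | intermediate
16 | 8β-(triisopropylsilyloxy)-12-nordriman-11-ol | CC1(C)CCC[C@]2(C)[C@@H](CO)[C@@H](O[Si](C(C)C)(C(C)C)C(C)C)CC[C@@H]12 | intermediate
17 | 11-benzyloxy-8β-(triisopropylsilyloxy)-12-nordrimane | CC1(C)CCC[C@]2(C)[C@@H](COCc3ccccc3)[C@@H](O[Si](C(C)C)(C(C)C)C(C)C)CC[C@@H]12 | intermediate
18 | 11-benzyloxy-12-nordriman-8β-ol | CC1(C)CCC[C@]2(C)[C@@H](COCc3ccccc3)[C@@H](O)CC[C@@H]12 | intermediate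
19 | 11-benzyloxy-12-nordriman-8-one | CC1(C)CCC[C@]2(C)[C@@H](COCc3ccccc3)C(=O)CC[C@@H]12 | intermediate
20 | 11-benzyloxydriman-8β-ol (8α-CH3) | CC1(C)CCC[C@]2(C)[C@@H](COCc3ccccc3)[C@@](C)(O)CC[C@@H]12 | intermediate
21 | 11-benzyloxy-8β-(triethylsilyloxy)drimane | CC1(C)CCC[C@]2(C)[C@@H](COCc3ccccc3)[C@@](C)(O[Si](CC)(CC)CC)CC[C@@H]12 | intermediate
22 | 8β-(triethylsilyloxy)driman-11-ol | CC1(C)CCC[C@]2(C)[C@@H](CO)[C@@](C)(O[Si](CC)(CC)CC)CC[C@@H]12 | intermediate
23 | 8β-(triethylsilyloxy)driman-11-al | CC1(C)CCC[C@]2(C)[C@@H](C=O)[C@@](C)(O[Si](CC)(CC)CC)CC[C@@H]12 | intermediate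
24 | 11-methylidyne-8β-(triethylsilyloxy)drimane (9β-ethynyl compound; alkyne carbons C11 and C1′) | CC1(C)CCC[C@]2(C)[C@@H](C#C)[C@@](C)(O[Si](CC)(CC)CC)CC[C@@H]12 | intermediate
25 | 3,4-di(propan-2-yloxy)cyclobut-3-ene-1,2-dione | CC(C)OC1=C(OC(C)C)C(=O)C1=O | starting material
26 | 4-hydroxy-2,3-di(propan-2-yloxy)cyclobut-2-en-1-one | CC(C)OC1=C(OC(C)C)C(O)C1=O | intermediate
27 | 3-(propan-2-yloxy)cyclobut-3-ene-1,2-dione | CC(C)OC1=CC(=O)C1=O | intermediate
28 | lithium acetylide of 24 | CC1(C)CCC[C@]2(C)[C@@H](C#C[Li])[C@@](C)(O[Si](CC)(CC)CC)CC[C@@H]12 | intermediate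
29 | 4-hydroxy-3-(propan-2-yloxy)-4-{[8β-(triethylsilyloxy)driman-11-ylidyne]methyl}cyclobut-2-en-1-one (both carbinol epimers) | CC1(C)CCC[C@]2(C)[C@@H](C#CC3(O)C(OC(C)C)=CC3=O)[C@@](C)(O[Si](CC)(CC)CC)CC[C@@H]12 | intermediate
30 | (2E)-4-(propan-2-yloxy)-2-[8β-(triethylsilyloxy)driman-11-ylidene]cyclopent-4-ene-1,3-dione (decalin cis to C2′) | CC1(C)CCC[C@]2(C)[C@@H](/C=C3\C(=O)C=C(OC(C)C)C3=O)[C@@](C)(O[Si](CC)(CC)CC)CC[C@@H]12 | intermediate
31 | (4S,5Z)-4-hydroxy-3-(propan-2-yloxy)-5-[8β-(triethylsilyloxy)driman-11-ylidene]cyclopent-2-en-1-one (5′S) | CC1(C)CCC[C@]2(C)[C@@H](/C=C3\C(=O)C=C(OC(C)C)[C@H]3O)[C@@](C)(O[Si](CC)(CC)CC)CC[C@@H]12 | intermediate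
32 | (4R,5E)-4-chloro-3-(propan-2-yloxy)-5-[8β-(triethylsilyloxy)driman-11-ylidene]cyclopent-2-en-1-one (5′R) | CC1(C)CCC[C@]2(C)[C@@H](/C=C3\C(=O)C=C(OC(C)C)[C@@H]3Cl)[C@@](C)(O[Si](CC)(CC)CC)CC[C@@H]12 | intermediate
33 | (4E,5R)-5-chloro-3-hydroxy-4-(8β-hydroxydriman-11-ylidene)cyclopent-2-en-1-one, i.e. (4E,5R)-5-chloro-3-hydroxy-4-{[(1R,2S,4aS,8aS)-2-hydroxy-2,5,5,8a-tetramethyldecahydronaphthalen-1-yl]methylidene}cyclopent-2-en-1-one | CC1(C)CCC[C@]2(C)[C@@H](/C=C3\C(O)=CC(=O)[C@@H]3Cl)[C@@](C)(O)CC[C@@H]12 | target

## Step count and least certain steps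

Total: 23 steps. Longest linear sequence: 20 steps (from 7 through steps 3–17 and 19–23). Steps 1, 2 and 18 are side branches.

**Step 7 (key step).**
- Risk: slow cycloaddition, because the C5–C10 bond joins a carbon next to quaternary C4 to a β,β-disubstituted dienophile carbon. A stepwise conjugate-addition pathway with silyl transfer or hydrolytic loss of the dienol ether may stop before C8–C9 closes. Endo/exo or facial selectivity may be eroded by the syn-axial methyl/methyl contact that develops between C4 and C10.
- Fallback: stereocontrol by a covalent auxiliary instead of the catalyst, setting out from 11 and 3. Commercial (4S)-4-benzyloxazolidin-2-one is acylated with 3 as in step 2 to give 3-[(E)-3-iodobut-2-enoyl]-(4S)-4-benzyloxazolidin-2-one F1. F1 is coupled with the borane 12 from 11 as in step 6 to give (4S)-4-benzyl-3-[(2E,8E,10E)-3,7,7-trimethyl-11-(triisopropylsilyloxy)undeca-2,8,10-trienoyl]oxazolidin-2-one F2. Me2AlCl (CH2Cl2, −30 °C) then promotes the same cycloaddition through the aluminium-chelated s-cis imide, whose benzyl group shields the Re face of C9, to give (4S)-4-benzyl-3-[8β-(triisopropylsilyloxy)-12-nordrim-6-en-11-oyl]oxazolidin-2-one F3. Hydrogenation gives (4S)-4-benzyl-3-[8β-(triisopropylsilyloxy)-12-nordriman-11-oyl]oxazolidin-2-one F4, and LiBH4 reduction of F4 returns to the route at 16.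

**Step 21.**
- Risk: poor facial selectivity, because both flanks of the C5′ ketone are sp2 carbons of similar size. Competing conjugate reduction at C11 of the s-cis alkylidene ketone is also possible.
- Fallback: separation and recycling in place of catalyst control, setting out from 30. Luche reduction (NaBH4, CeCl3·7H2O, MeOH, −78 °C) would give 31 together with its C5′ epimer, (4R,5Z)-4-hydroxy-3-(propan-2-yloxy)-5-[8β-(triethylsilyloxy)driman-11-ylidene]cyclopent-2-en-1-one F8. The two are diastereomers and should separate on silica. The configuration would be assigned by Mosher ester analysis, and F8 would be re-oxidised with MnO2 to 30 and recycled. The route is rejoined at 31.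

**Step 22.**
- Risk: loss of stereochemical fidelity through partial ionisation or allylic transposition of the doubly allylic oxyphosphonium salt, and phosphine-induced isomerisation of the C11=C1′ bond by reversible conjugate addition.
- Fallback: a two-stage, phosphine-free displacement through an isolated sulfonate, setting out from 31. MsCl and Et3N (CH2Cl2, −40 °C) give the methanesulfonate of 31, (1S,5Z)-4-oxo-2-(propan-2-yloxy)-5-[8β-(triethylsilyloxy)driman-11-ylidene]cyclopent-2-en-1-yl methanesulfonate F9. LiCl in DMF at 0 °C then displaces it with inversion, and the route is rejoined at 32.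

**Step 23.**
- Risk: epimerisation at C5′ and loss of the alkene geometry, by enolisation of the C4′ oxocarbenium intermediate towards C5′ or by prototropy to the endocyclic chloro-enedione tautomer. Acid-induced dehydration of the tertiary C8 alcohol is also possible.
- Fallback: dealkylative, non-hydrolytic unmasking in two stages, setting out from 32. BCl3 (CH2Cl2, −78 °C) cleaves the oxygen–isopropyl bond without water and gives (4E,5R)-5-chloro-3-hydroxy-4-[8β-(triethylsilyloxy)driman-11-ylidene]cyclopent-2-en-1-one F10. HF·pyridine (THF, 0 °C) then removes the silyl group, and the route is rejoined at 33.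

**Step 20.**
- Risk: competing oxypalladation or slow protonolysis of the vinyl–palladium intermediate, and geometric isomerisation of the new exocyclic alkene by acid or palladium hydride, which would put the decalin cis to C5′.
- Fallback: ring C built by aldol condensation instead of ring expansion, setting out from 23. Cyclopentane-1,3-dione and propan-2-ol (TsOH) give 3-(propan-2-yloxy)cyclopent-2-en-1-one F5. The kinetic lithium enolate of F5 (LDA, THF, −78 °C) adds to 23 to give 5-[11-hydroxy-8β-(triethylsilyloxy)driman-11-yl]-3-(propan-2-yloxy)cyclopent-2-en-1-one F6. MsCl/Et3N and then DBU dehydrate F6 to 3-(propan-2-yloxy)-5-[8β-(triethylsilyloxy)driman-11-ylidene]cyclopent-2-en-1-one F7. Allylic oxidation of the doubly activated C5′ methylene of F7 (SeO2, dioxane) rejoins the route at 30. This fallback gives the alkene geometry of a condensation, which is probably the one with the decalin remote from C2′, so the isomers would have to be separated or equilibrated.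

## Further compounds

F1 | step 7 | 3-[(E)-3-iodobut-2-enoyl]-(4S)-4-benzyloxazolidin-2-one | C/C(I)=C\C(=O)N1[C@@H](Cc2ccccc2)COC1=O
F2 | step 7 | (4S)-4-benzyl-3-[(2E,8E,10E)-3,7,7-trimethyl-11-(triisopropylsilyloxy)undeca-2,8,10-trienoyl]oxazolidin-2-one | O=C(N1[C@@H](Cc2ccccc2)COC1=O)/C=C(\C)CCCC(C)(C)/C=C/C=C/O[Si](C(C)C)(C(C)C)C(C)C
F3 | step 7 | (4S)-4-benzyl-3-[8β-(triisopropylsilyloxy)-12-nordrim-6-en-11-oyl]oxazolidin-2-one | CC1(C)CCC[C@]2(C)[C@@H](C(=O)N3[C@@H](Cc4ccccc4)COC3=O)[C@@H](O[Si](C(C)C)(C(C)C)C(C)C)C=C[C@@H]12
F4 | step 7 | (4S)-4-benzyl-3-[8β-(triisopropylsilyloxy)-12-nordriman-11-oyl]oxazolidin-2-one | CC1(C)CCC[C@]2(C)[C@@H](C(=O)N3[C@@H](Cc4ccccc4)COC3=O)[C@@H](O[Si](C(C)C)(C(C)C)C(C)C)CC[C@@H]12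
F5 | step 20 | 3-(propan-2-yloxy)cyclopent-2-en-1-one | CC(C)OC1=CC(=O)CC1
F6 | step 20 | 5-[11-hydroxy-8β-(triethylsilyloxy)driman-11-yl]-3-(propan-2-yloxy)cyclopent-2-en-1-one (mixture at the two new centres) | CC1(C)CCC[C@]2(C)[C@@H](C(O)C3CC(OC(C)C)=CC3=O)[C@@](C)(O[Si](CC)(CC)CC)CC[C@@H]12
F7 | step 20 | 3-(propan-2-yloxy)-5-[8β-(triethylsilyloxy)driman-11-ylidene]cyclopent-2-en-1-one (alkene geometry as formed) | CC1(C)CCC[C@]2(C)[C@@H](C=C3CC(OC(C)C)=CC3=O)[C@@](C)(O[Si](CC)(CC)CC)CC[C@@H]12
F8 | step 21 | (4R,5Z)-4-hydroxy-3-(propan-2-yloxy)-5-[8β-(triethylsilyloxy)driman-11-ylidene]cyclopent-2-en-1-one | CC1(C)CCC[C@]2(C)[C@@H](/C=C3\C(=O)C=C(OC(C)C)[C@@H]3O)[C@@](C)(O[Si](CC)(CC)CC)CC[C@@H]12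
F9 | step 22 | (1S,5Z)-4-oxo-2-(propan-2-yloxy)-5-[8β-(triethylsilyloxy)driman-11-ylidene]cyclopent-2-en-1-yl methanesulfonate | CC1(C)CCC[C@]2(C)[C@@H](/C=C3\C(=O)C=C(OC(C)C)[C@H]3OS(C)(=O)=O)[C@@](C)(O[Si](CC)(CC)CC)CC[C@@H]12
F10 | step 23 | (4E,5R)-5-chloro-3-hydroxy-4-[8β-(triethylsilyloxy)driman-11-ylidene]cyclopent-2-en-1-one | CC1(C)CCC[C@]2(C)[C@@H](/C=C3\C(O)=CC(=O)[C@@H]3Cl)[C@@](C)(O[Si](CC)(CC)CC)CC[C@@H]12
A1 | alternative 1 | 4-chloro-5-(8β-hydroxydriman-11-yl)cyclopent-4-ene-1,3-dione | CC1(C)CCC[C@]2(C)[C@@H](CC3=C(Cl)C(=O)CC3=O)[C@@](C)(O)CC[C@@H]12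
A2 | alternative 1 | 3-chloro-5-hydroxy-2-(8β-hydroxydriman-11-yl)cyclohexa-2,5-diene-1,4-dione | CC1(C)CCC[C@]2(C)[C@@H](CC3=C(Cl)C(=O)C(O)=CC3=O)[C@@](C)(O)CC[C@@H]12
A3 | alternative 2 | methyl 2,8-dioxo-12-nordriman-11-oate (trans-fused) | CC1(C)CC(=O)C[C@]2(C)[C@@H](C(=O)OC)C(=O)CC[C@@H]12
A4 | alternative 2 | methyl 3-oxo-5-[(1S)-2,6,6-trimethyl-4-oxocyclohex-2-en-1-yl]pentanoate | CC1(C)CC(=O)C=C(C)[C@H]1CCC(=O)CC(=O)OC
A5 | alternative 2 | (S)-α-ionone, (3E)-4-[(1S)-2,6,6-trimethylcyclohex-2-en-1-yl]but-3-en-2-one | CC1(C)CCC=C(C)[C@H]1/C=C/C(C)=O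
A6 | alternative 3 | 8β-hydroxydriman-11-oic acid 8,11-β-lactone | CC1(C)CCC[C@]2(C)[C@@H](C(=O)O3)[C@]3(C)CC[C@@H]12
A7 | alternative 3 | 8-oxo-8,9-secodriman-11-oic acid, 2-[1,3,3-trimethyl-2-(3-oxobutyl)cyclohexyl]acetic acid (5α-H, 10β-CH3) | CC1(C)CCC[C@](C)(CC(=O)O)[C@H]1CCC(C)=O
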